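The numbering is that of the daucanes. Ring A (cyclopentane) is C1 (quaternary, CH3), C2 (OAc), C3, C4 (OH, isopropyl), C5. Ring B (cycloheptene) is C1, C5, C6 (anisate), C7, C8=C9, C10. The plan rests on the C3–C4 bond: the oxygen at C2 and the C4 carbinol form a β-ketol pattern inside ring A. The precursor is a monocyclic trans-1,2-diacylcycloheptene, acetyl on C1 and isobutyryl on C5. Kinetic enolisation of the acetyl group and aldol addition to the C4 ketone close ring A away from the ring fusion. This builds the crowded C4 carbinol and leaves a C2 ketone for hydroxyl-directed reduction. A dianionic Claisen rearrangement sets C1/C5, and metathesis closes ring B.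

Key step: step 10

Remark: β is the face of the bicycle that carries the C1 methyl group. The target is 1β-CH3, 2α-OAc, 4β-OH, 5α-H, 6α-O-anisoyl, that is (1R,2S,4R,5S,6S) in this numbering.

Step 1
Reactants: 1 ethyl (3R)-4-chloro-3-hydroxybutanoate
Product: 2 ethyl 2-[(2R)-oxiran-2-yl]acetate
Conditions: Ag2O, 1,2-dimethoxyethane, 60 °C, dark
Reagents that add atoms: none
Why: Halohydrin-to-epoxide closure (intramolecular Williamson etherification) is driven by precipitation of AgCl under non-basic conditions, which should avoid isomerisation to the 4-hydroxycrotonate, and the C–O bond at the stereocentre (later C6) is not touched.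

Step 2
Reactants: 2 ethyl 2-[(2R)-oxiran-2-yl]acetate
Product: 3 ethyl (3S)-3-hydroxy-5-methylhex-5-enoate
Conditions: CH2=C(CH3)MgBr, CuI (10 mol %), THF, −40 °C; aq. NH4Cl
Reagents that add atoms: isopropenylmagnesium bromide, CC(=C)[Mg]Br
Why: Copper-catalysed SN2 opening of a terminal epoxide by a Grignard reagent occurs at the unsubstituted carbon (later C7) faster than attack on the ester at this temperature, and the stereocentre is untouched (R becomes S only through the CIP priorities).

Step 3
Reactants: 4 pent-1-en-4-yne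
Product: 7 (2E)-3-methylhexa-2,5-dien-1-ol, via alkenylalane 5 (not isolated), via lithium alanate 6 (not isolated)
Conditions: Me3Al, Cp2ZrCl2 (20 mol %), CH2Cl2, 0 → 23 °C; n-BuLi, THF/hexane, −78 → 0 °C; (CH2O)n, 23 °C; then H2O
Reagents that add atoms: trimethylaluminium, C[Al](C)C; formaldehyde (as paraformaldehyde), C=O
Why: Zirconium-catalysed (Negishi) carboalumination adds CH3 and Al syn across the terminal alkyne much faster than across the isolated alkene, and the derived alanate adds to formaldehyde with retention, which fixes the E geometry that later defines C1.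

Step 4
Reactants: 3 ethyl (3S)-3-hydroxy-5-methylhex-5-enoate; 7 (2E)-3-methylhexa-2,5-dien-1-ol
Product: 8 (2E)-3-methylhexa-2,5-dien-1-yl (3S)-3-hydroxy-5-methylhex-5-enoate
Conditions: Ti(OEt)4 (10 mol %), toluene, 90 °C, EtOH distilled off
Reagents that add atoms: none
Why: Titanate-catalysed transesterification is a neutral method that tolerates β-hydroxy esters and is driven by removal of ethanol, and no stereocentre takes part.

Step 5
Reactants: 8 (2E)-3-methylhexa-2,5-dien-1-yl (3S)-3-hydroxy-5-methylhex-5-enoate
Product: 10 (2S,3S)-3-hydroxy-5-methyl-2-[(3S)-3-methylhexa-1,5-dien-3-yl]hex-5-enoic acid, via dilithio enolate 9 (not isolated)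
Conditions: LiN(iPr)2 (2.2 equiv), THF, −78 °C, then 23 → 45 °C; 1 M HCl
Reagents that add atoms: none
Why: In this dianionic ester-enolate Claisen rearrangement ([3,3]) the lithium-bridged enolate holds C6 cis to OLi, the chair transition state with the E alkene puts the allyl CH2 (C10) equatorial and CH3 axial (this sets C1 relative to C5), and the allyl unit reaches the enolate face anti to the C7 chain of the chelate, as in Fráter–Seebach alkylation (5,6-anti).

Step 6
Reactants: 10 (2S,3S)-3-hydroxy-5-methyl-2-[(3S)-3-methylhexa-1,5-dien-3-yl]hex-5-enoic acid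
Product: 11 (2S,3S)-3-(4-methoxybenzoyloxy)-5-methyl-2-[(3S)-3-methylhexa-1,5-dien-3-yl]hex-5-enoic acid
Conditions: 4-MeOC6H4COCl, pyridine, DMAP (cat.), CH2Cl2, 0 → 23 °C; aqueous work-up
Reagents that add atoms: 4-methoxybenzoyl chloride, COc1ccc(cc1)C(Cl)=O
Why: DMAP-catalysed O-acylation installs the final C6 ester early so that it also serves as the hydroxyl protection, any acyl group taken up by the carboxyl group is lost again in the aqueous work-up, and the C6–O bond is retained.

Step 7
Reactants: 11 (2S,3S)-3-(4-methoxybenzoyloxy)-5-methyl-2-[(3S)-3-methylhexa-1,5-dien-3-yl]hex-5-enoic acid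
Product: 13 (4S,5S)-2,7-dimethyl-4-[(3S)-3-methylhexa-1,5-dien-3-yl]-3-oxooct-7-en-5-yl 4-methoxybenzoate, via acid chloride 12 (not isolated)
Conditions: (COCl)2, DMF (cat.), CH2Cl2, 0 → 23 °C, evaporate; iPrMgCl, Fe(acac)3 (3 mol %), THF, −78 °C
Reagents that add atoms: isopropylmagnesium chloride, CC(C)[Mg]Cl
Why: Iron-catalysed acylation of a Grignard reagent by an acid chloride is fast at −78 °C even for branched partners, stops at the ketone and spares aryl esters and alkenes, so C5 should keep its configuration.

Step 8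
Reactants: 13 (4S,5S)-2,7-dimethyl-4-[(3S)-3-methylhexa-1,5-dien-3-yl]-3-oxooct-7-en-5-yl 4-methoxybenzoate
Product: 14 (1S,6S,7S)-6-ethenyl-3,6-dimethyl-7-(2-methylpropanoyl)cyclohept-3-en-1-yl 4-methoxybenzoate
Conditions: second-generation Grubbs catalyst RuCl2(=CHPh)(PCy3)(SIMes) (5 mol %), CH2Cl2 (2 mM), 40 °C
Reagents that add atoms: none
Why: In this ring-closing metathesis the catalyst loads on the unhindered allyl terminus (C9) and closes onto the methallyl alkene to give ring B with its C8=C9 bond, while the neopentyl vinyl group on C1 is too hindered to initiate and could only give a four-membered ring from the C9 carbene.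

Step 9
Reactants: 14 (1S,6S,7S)-6-ethenyl-3,6-dimethyl-7-(2-methylpropanoyl)cyclohept-3-en-1-yl 4-methoxybenzoate
Product: 15 (1S,6R,7S)-6-acetyl-3,6-dimethyl-7-(2-methylpropanoyl)cyclohept-3-en-1-yl 4-methoxybenzoate
Conditions: PdCl2 (20 mol %), CuCl, O2 (1 atm), DMF/H2O 7:1, 23 → 40 °C
Reagents that add atoms: water, O
Why: In the Wacker–Tsuji oxidation divalent palladium binds only the monosubstituted vinyl group (the trisubstituted ring alkene is inert), Markovnikov attack of water gives the methyl ketone C2(=O)–C3H3, and no stereocentre is touched.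

Step 10
Reactants: 15 (1S,6R,7S)-6-acetyl-3,6-dimethyl-7-(2-methylpropanoyl)cyclohept-3-en-1-yl 4-methoxybenzoate
Product: 18 (1R,4R,5S,6S)-4-hydroxy-6-(4-methoxybenzoyloxy)dauc-8-en-2-one, via lithium enolate 16 (not isolated), via lithium aldolate 17 (not isolated)
Conditions: LiN(iPr)2 (1.05 equiv), THF, −78 °C, then −40 °C; AcOH/THF at −78 °C
Reagents that add atoms: none
Why: LiN(iPr)2 removes a proton from the acetyl CH3 (C3), the only unhindered α-position (C1 is quaternary, C5–H and the isopropyl methine are tertiary and shielded), and C3 of enolate 16 adds to the C4 ketone, which the trans-diequatorial C1/C5 substituents hold gauche to it, before cold acetic acid traps aldolate 17 as ketol 18. The reaction type is the intramolecular aldol addition of a 1,4-diketone stopped at the β-ketol stage, the first half of the classical cyclopentenone annulation. Ring A closes in the 5-(enolendo)-exo-trig mode, the geometrically harder enolate mode but the one through which all 1,4-diketone cyclisations run. The only new stereocentre, C4, is controlled by C5 and C1: the isopropyl group turns to the α face beside C5–H, away from C6 and the β methyl on C1, so O4 ends β, where lithium can also bridge to the C6 ester oxygen. C1, C5 and C6 are not touched because the new bond lies away from the ring fusion. The step needs site-selective enolisation and an addition faster than proton transfer to C5 (which would expel the anisate), and low temperature, one equivalent of base and the electron-rich, sluggish anisate should secure this.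

Step 11
Reactants: 18 (1R,4R,5S,6S)-4-hydroxy-6-(4-methoxybenzoyloxy)dauc-8-en-2-one
Product: 19 (1R,2S,4R,5S,6S)-2,4-dihydroxydauc-8-en-6-yl 4-methoxybenzoate
Conditions: Me4NBH(OAc)3, MeCN/AcOH 1:1, −30 °C
Reagents that add atoms: none
Why: In the Evans–Saksena reduction the 4β-hydroxyl replaces an acetate on boron and delivers hydride inside the complex to the β face of the C2 ketone, giving the 2α-alcohol anti to O4, while the reagent leaves unbound ketones and esters alone.

Step 12
Reactants: 19 (1R,2S,4R,5S,6S)-2,4-dihydroxydauc-8-en-6-yl 4-methoxybenzoate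
Product: 20 (1R,2S,4R,5S,6S)-2-acetoxy-4-hydroxydauc-8-en-6-yl 4-methoxybenzoate (target)
Conditions: Ac2O, pyridine, DMAP (cat.), CH2Cl2, 0 °C
Reagents that add atoms: acetic anhydride, CC(=O)OC(C)=O
Why: DMAP-catalysed acetylation takes the secondary C2 hydroxyl, while the tertiary, flanked C4 hydroxyl should not react under these conditions.

Compound list
1 | ethyl (3R)-4-chloro-3-hydroxybutanoate | CCOC(=O)C[C@@H](O)CCl | starting material
2 | ethyl 2-[(2R)-oxiran-2-yl]acetate | CCOC(=O)C[C@@H]1CO1 | intermediate
3 | ethyl (3S)-3-hydroxy-5-methylhex-5-enoate | CCOC(=O)C[C@@H](O)CC(C)=C | intermediate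
4 | pent-1-en-4-yne | C=CCC#C | starting material
5 | dimethyl[(1E)-2-methylpenta-1,4-dien-1-yl]alane | C=CC/C(C)=C/[Al](C)C | intermediate
6 | lithium butyl(dimethyl)[(1E)-2-methylpenta-1,4-dien-1-yl]aluminate | [Li+].C=CC/C(C)=C/[Al-](C)(C)CCCC | intermediate
7 | (2E)-3-methylhexa-2,5-dien-1-ol | C=CC/C(C)=C/CO | intermediate
8 | (2E)-3-methylhexa-2,5-dien-1-yl (3S)-3-hydroxy-5-methylhex-5-enoate | C=CC/C(C)=C/COC(=O)C[C@@H](O)CC(C)=C | intermediate
9 | chelated dilithio ester enolate of 8 (OLi cis to C6) | [Li]O/C(OC/C=C(\C)CC=C)=C\[C@@H](O[Li])CC(C)=C | intermediate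
10 | (2S,3S)-3-hydroxy-5-methyl-2-[(3S)-3-methylhexa-1,5-dien-3-yl]hex-5-enoic acid | OC(=O)[C@H]([C@@H](O)CC(C)=C)[C@](C)(C=C)CC=C | intermediate
11 | (2S,3S)-3-(4-methoxybenzoyloxy)-5-methyl-2-[(3S)-3-methylhexa-1,5-dien-3-yl]hex-5-enoic acid | OC(=O)[C@H]([C@@H](OC(=O)c1ccc(OC)cc1)CC(C)=C)[C@](C)(C=C)CC=C | intermediate
12 | acid chloride of 11 | ClC(=O)[C@H]([C@@H](OC(=O)c1ccc(OC)cc1)CC(C)=C)[C@](C)(C=C)CC=C | intermediate
13 | (4S,5S)-2,7-dimethyl-4-[(3S)-3-methylhexa-1,5-dien-3-yl]-3-oxooct-7-en-5-yl 4-methoxybenzoate | CC(C)C(=O)[C@H]([C@@H](OC(=O)c1ccc(OC)cc1)CC(C)=C)[C@](C)(C=C)CC=C | intermediate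
14 | (1S,6S,7S)-6-ethenyl-3,6-dimethyl-7-(2-methylpropanoyl)cyclohept-3-en-1-yl 4-methoxybenzoate | CC(C)C(=O)[C@@H]1[C@@H](OC(=O)c2ccc(OC)cc2)CC(C)=CC[C@@]1(C)C=C | intermediate
15 | (1S,6R,7S)-6-acetyl-3,6-dimethyl-7-(2-methylpropanoyl)cyclohept-3-en-1-yl 4-methoxybenzoate | CC(C)C(=O)[C@@H]1[C@@H](OC(=O)c2ccc(OC)cc2)CC(C)=CC[C@@]1(C)C(C)=O | intermediate
16 | lithium enolate of the acetyl group of 15 | CC(C)C(=O)[C@@H]1[C@@H](OC(=O)c2ccc(OC)cc2)CC(C)=CC[C@@]1(C)C(=C)O[Li] | intermediate
17 | lithium 4β-alkoxide (aldolate) of 18 | COc1ccc(C(=O)O[C@H]2CC(C)=CC[C@@]3(C)C(=O)C[C@@](O[Li])(C(C)C)[C@H]23)cc1 | intermediate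
18 | (1R,4R,5S,6S)-4-hydroxy-6-(4-methoxybenzoyloxy)dauc-8-en-2-one (trans-fused, 4β-OH, 6α-ester) | COc1ccc(C(=O)O[C@H]2CC(C)=CC[C@@]3(C)C(=O)C[C@@](O)(C(C)C)[C@H]23)cc1 | intermediate
19 | (1R,2S,4R,5S,6S)-2,4-dihydroxydauc-8-en-6-yl 4-methoxybenzoate (2α-OH, 4β-OH) | COc1ccc(C(=O)O[C@H]2CC(C)=CC[C@@]3(C)[C@@H](O)C[C@@](O)(C(C)C)[C@H]23)cc1 | intermediate
20 | (1R,2S,4R,5S,6S)-2-acetoxy-4-hydroxydauc-8-en-6-yl 4-methoxybenzoate | COc1ccc(C(=O)O[C@H]2CC(C)=CC[C@@]3(C)[C@@H](OC(C)=O)C[C@@](O)(C(C)C)[C@H]23)cc1 | target

Total step count: 12. Longest linear sequence: 11 steps (1, 2, 4 to 12).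

Steps most likely to fail

Step 10. Closure onto the doubly α-branched C4 ketone may be slow. The aldolate could then revert, the enolate could pass a proton to C5 with β-elimination of the anisate, or the C4 alkoxide could pick up the anisoyl group. The fallback gives up the metal enolate and sets out from 15. Enolisation with LiN(iPr)2 in the presence of Me3SiCl at −78 °C gives the isolable trimethylsilyl enol ether F1. This neutral nucleophile is then closed onto the C4 ketone activated by TiCl4 in CH2Cl2 at −78 °C (Mukaiyama aldol). The titanium chelate holds the adduct and no free alkoxide is present. Aqueous work-up returns the route at 18.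

Step 5. The dilithio enolate may break down by loss of the allylic alkoxide before the slow bond formation to a fully substituted carbon, or facial selectivity may erode on warming.

Step 7. The Grignard reagent may act as a base on the hindered acid chloride. Ketene formation or enolisation would cost the C5 configuration or the anisate. The fallback sets out from 10, before acylation. Coupling with MeNHOMe·HCl (EDC, HOBt, iPr2NEt) gives the Weinreb amide F2. Excess iPrMgCl at 0 °C adds through the chelated tetrahedral intermediate to give the hydroxy ketone F3. Acylation with 4-methoxybenzoyl chloride, pyridine and DMAP returns the route at 13.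

Further compounds
F1 | step 10 | trimethylsilyl enol ether of the acetyl group of 15 | CC(C)C(=O)[C@@H]1[C@@H](OC(=O)c2ccc(OC)cc2)CC(C)=CC[C@@]1(C)C(=C)O[Si](C)(C)C
F2 | step 7 | N-methoxy-N-methylamide of acid 10 | CON(C)C(=O)[C@H]([C@@H](O)CC(C)=C)[C@](C)(C=C)CC=C
F3 | step 7 | (4S,5S)-5-hydroxy-2,7-dimethyl-4-[(3S)-3-methylhexa-1,5-dien-3-yl]oct-7-en-3-one | CC(C)C(=O)[C@H]([C@@H](O)CC(C)=C)[C@](C)(C=C)CC=C
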